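## Retrosynthetic overview
1. Bridge: cut the C(ring B)–CH2 bond. This gives the o-quinone methide of the aromatic half (from its Mannich base, with CH2 from an iminium salt) and the free enol carbon of the (R)-configured dearomatised half.
2. Stereocentre: cut the C–CH3 bond with reversed polarity. The ring carbon becomes an enolonium (phenolate oxygen bound to a chiral aryl-λ3-iodane) and CH3 comes from Me2Zn. Two normally nucleophilic carbons are joined, the flat arene is dearomatised, and the only stereocentre is set in one operation.
3. Flat precursor: 3-bromo-5-geranyl-2,4,6-trihydroxyacetophenone. It comes from trihydroxyacetophenone by bromination (a temporary block on the future bridge carbon) and C-geranylation.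
4. Aromatic half: from phloroglucinol by Friedel–Crafts butyrylation and C-prenylation.
5. Rings: none is built. Both six-membered rings are bought as phloroglucinols, ring B is dearomatised in the key step, and the two rings are joined last.

Assumption: the chiral iodane of step 3 is treated as a known, recoverable reagent (peracid oxidation of the iodoarene made from 2-iodoresorcinol and enantiopure methyl lactate, not counted as steps); both enantiomers can be made this way, and the one that leads to the (R) centre of 8 is assigned by a test reaction.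

## Route

Step 1
Reactants: 1 2',4',6'-trihydroxyacetophenone
Product: 2 1-(3-bromo-2,4,6-trihydroxyphenyl)ethan-1-one
Conditions: NBS (1.0 equiv), MeCN, −30 → 0 °C
Reagents that add atoms: N-bromosuccinimide, O=C1CCC(=O)N1Br
Why: Electrophilic aromatic bromination (SEAr) of the very electron-rich ring; the two ring CH are equivalent, one equivalent of NBS at low temperature stops at the monobromide, and the bromine is a removable block for the carbon that later carries the bridge.

Step 2
Reactants: 2 1-(3-bromo-2,4,6-trihydroxyphenyl)ethan-1-one; 3 geranyl bromide [(2E)-1-bromo-3,7-dimethylocta-2,6-diene]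
Product: 4 1-{3-bromo-5-[(2E)-3,7-dimethylocta-2,6-dien-1-yl]-2,4,6-trihydroxyphenyl}ethan-1-one
Conditions: K2CO3 (1.1 equiv), acetone, 45 °C
Reagents that add atoms: none
Why: Base-mediated C-alkylation of the ambident phloroglucinolate (SN2 at the primary allylic bromide, so the E-alkene and the linear attachment are kept), and because bromine occupies the other position the usual 3,5-dialkylation cannot occur.

Step 3 (key step)
Reactants: 4 1-{3-bromo-5-[(2E)-3,7-dimethylocta-2,6-dien-1-yl]-2,4,6-trihydroxyphenyl}ethan-1-one; 5 2,6-bis[1-(methoxycarbonyl)ethoxy]-1-(diacetoxyiodo)benzene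
Product: 8 (4R)-2-acetyl-4-[(2E)-3,7-dimethylocta-2,6-dien-1-yl]-3,5-dihydroxy-4-methylcyclohexa-2,5-dien-1-one, via O-iodanyl enolonium 6 (not isolated), via bromodienone 7 (not isolated)
Conditions: (i) Me2Zn (3.2 equiv), CH2Cl2/toluene, −78 °C; (ii) 5 (1.1 equiv, enantiomer chosen for (4R)-8), −78 → −30 °C; (iii) AcOH, Zn dust, 0 °C → rt; 8 extracted into aq. NaHCO3, iodoarene recovered from the organic layer
Reagents that add atoms: dimethylzinc, C[Zn]C
Why: Proposed new method: the MeZn phenolate oxygen flanked by Br and geranyl (the one not tied up in the acetyl chelate) displaces an acetate on the chiral λ3-iodane to give 6, an O-iodanyl enolonium (phenoxenium equivalent) whose geranyl-bearing carbon, normally the nucleophilic carbon of a vinylogous 1,3-dicarbonyl, is now electrophilic, a neighbouring Zn–CH3 bond attacks it in SN2′ fashion with reductive loss of the aryl iodide, and the C2-symmetric lactate arms cover one face of the flat ring so that methyl enters from the open face and sets the quaternary centre (labelled S in 7 and R in 8 only because Br changes the CIP ranking); only ArO–ZnMe units and no free Me2Zn are present when 5 is added, Br blocks the one ring CH that would otherwise give an iodonium ylide or C–H methylation and is then removed in the same flask as a 2-bromo-1,3-dione by Zn/AcOH, and methyl rather than geranyl is the nucleophile because allyl metals would attack through their γ-carbon and give the branched isomer; the closest known reaction types are the racemic oxidative α-alkylation of 1,3-dicarbonyl compounds with dialkylzincs and Koser-type iodanes, and the enantioselective dearomatisation of phenols with lactate-derived aryl-λ3-iodanes.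

Step 4
Reactants: 9 phloroglucinol; 10 butyryl chloride
Product: 11 1-(2,4,6-trihydroxyphenyl)butan-1-one
Conditions: AlCl3 (3.5 equiv), CH2Cl2/MeNO2, 0 → 40 °C; aq. HCl work-up
Reagents that add atoms: none
Why: Friedel–Crafts acylation; the first acyl group, held in a chelate with the ortho oxygens, deactivates the ring so that monoacylation is clean.

Step 5
Reactants: 11 1-(2,4,6-trihydroxyphenyl)butan-1-one; 12 prenyl bromide (1-bromo-3-methylbut-2-ene)
Product: 13 1-[2,4,6-trihydroxy-3-(3-methylbut-2-en-1-yl)phenyl]butan-1-one
Conditions: KOH (1.0 equiv), 12 (0.9 equiv), H2O, 0 °C → rt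
Reagents that add atoms: none
Why: C-prenylation of the phloroglucinolate in water (SN2, hydrogen-bonded phenolate oxygens favour C- over O-attack); the bromide is limiting so the mono-prenyl compound predominates and unreacted 11 is recycled.

Step 6
Reactants: 13 1-[2,4,6-trihydroxy-3-(3-methylbut-2-en-1-yl)phenyl]butan-1-one; 8 (4R)-2-acetyl-4-[(2E)-3,7-dimethylocta-2,6-dien-1-yl]-3,5-dihydroxy-4-methylcyclohexa-2,5-dien-1-one
Product: 16 CNP0227753.1 [(4R)-2-acetyl-6-{[3-butanoyl-2,4,6-trihydroxy-5-(3-methylbut-2-en-1-yl)phenyl]methyl}-4-[(2E)-3,7-dimethylocta-2,6-dien-1-yl]-3,5-dihydroxy-4-methylcyclohexa-2,5-dien-1-one], via Mannich base 14 (not isolated), via ortho-quinone methide 15 (not isolated)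
Conditions: (i) 13, Me2N=CH2+ I− (1.0 equiv), MeCN, 0 °C → rt; (ii) 8 (1.0 equiv), NaOAc (1.1 equiv), 60 °C; dilute HCl work-up
Reagents that add atoms: Eschenmoser's salt (N,N-dimethylmethyleneiminium iodide), C=[N+](C)C.[I-]
Why: Mannich reaction at the single free aromatic CH, thermal loss of dimethylamine to the o-quinone methide, and conjugate (Michael) addition of the only free ring carbon of vinylogous acid 8 give the unsymmetrical dimer without the homodimers of a formaldehyde condensation; no stereocentre is formed and the quaternary centre of 8 cannot epimerise.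

## Compound list
1 | 2',4',6'-trihydroxyacetophenone | CC(=O)c1c(O)cc(O)cc1O | starting material
2 | 1-(3-bromo-2,4,6-trihydroxyphenyl)ethan-1-one | CC(=O)c1c(O)cc(O)c(Br)c1O | intermediate
3 | geranyl bromide | BrC/C=C(\C)CCC=C(C)C | starting material
4 | 1-{3-bromo-5-[(2E)-3,7-dimethylocta-2,6-dien-1-yl]-2,4,6-trihydroxyphenyl}ethan-1-one | CC(=O)c1c(O)c(Br)c(O)c(C/C=C(\C)CCC=C(C)C)c1O | intermediate
5 | 2,6-bis[1-(methoxycarbonyl)ethoxy]-1-(diacetoxyiodo)benzene | CC(=O)OI(OC(C)=O)c1c(OC(C)C(=O)OC)cccc1OC(C)C(=O)OC | starting material (C2-symmetric chiral oxidant, one enantiomer, see assumption; the SMILES of 5 and 6 omit the configuration of the lactate arms)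
6 | O-iodanyl enolonium: 4 bound through the oxygen between C–Br and C–geranyl to the I(III) centre of 5 in place of one acetate (other OH drawn free, MeZn phenolates in the flask) | CC(=O)c1c(O)c(Br)c(OI(OC(C)=O)c2c(OC(C)C(=O)OC)cccc2OC(C)C(=O)OC)c(C/C=C(\C)CCC=C(C)C)c1O | intermediate (not isolated)
7 | (4S)-2-acetyl-6-bromo-4-[(2E)-3,7-dimethylocta-2,6-dien-1-yl]-3,5-dihydroxy-4-methylcyclohexa-2,5-dien-1-one (same spatial arrangement as 8) | O=C1C(Br)=C(O)[C@@](C)(C/C=C(\C)CCC=C(C)C)C(O)=C1C(C)=O | intermediate (not isolated)
8 | (4R)-2-acetyl-4-[(2E)-3,7-dimethylocta-2,6-dien-1-yl]-3,5-dihydroxy-4-methylcyclohexa-2,5-dien-1-one | O=C1C=C(O)[C@@](C)(C/C=C(\C)CCC=C(C)C)C(O)=C1C(C)=O | intermediate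
9 | phloroglucinol | Oc1cc(O)cc(O)c1 | starting material
10 | butyryl chloride | CCCC(=O)Cl | starting material
11 | 1-(2,4,6-trihydroxyphenyl)butan-1-one | CCCC(=O)c1c(O)cc(O)cc1O | intermediate
12 | prenyl bromide | CC(C)=CCBr | starting material
13 | 1-[2,4,6-trihydroxy-3-(3-methylbut-2-en-1-yl)phenyl]butan-1-one | CCCC(=O)c1c(O)c(CC=C(C)C)c(O)cc1O | intermediate
14 | 1-{3-[(dimethylamino)methyl]-2,4,6-trihydroxy-5-(3-methylbut-2-en-1-yl)phenyl}butan-1-one | CCCC(=O)c1c(O)c(CC=C(C)C)c(O)c(CN(C)C)c1O | intermediate (not isolated)
15 | 2-butanoyl-3,5-dihydroxy-4-(3-methylbut-2-en-1-yl)-6-methylidenecyclohexa-2,4-dien-1-one | CCCC(=O)C1=C(O)C(CC=C(C)C)=C(O)C(=C)C1=O | intermediate (not isolated)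
16 | CNP0227753.1, (4R)-2-acetyl-6-{[3-butanoyl-2,4,6-trihydroxy-5-(3-methylbut-2-en-1-yl)phenyl]methyl}-4-[(2E)-3,7-dimethylocta-2,6-dien-1-yl]-3,5-dihydroxy-4-methylcyclohexa-2,5-dien-1-one | CCCC(=O)c1c(O)c(CC=C(C)C)c(O)c(CC2=C(O)[C@@](C)(C/C=C(\C)CCC=C(C)C)C(O)=C(C(C)=O)C2=O)c1O | target

## Step count and risks
Total steps: 6. Longest linear sequence: 4 (steps 1, 2, 3, 6).

**Step 3 (highest risk).** No enantioselective version of this methyl transfer is known. The iodane may oxidise Zn–CH3 directly. Enolonium 6 may lose an allylic proton, giving a vinyl quinone methide and then a chromene. The ee may also be modest.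
The fallback sets out from 4 and uses the reaction in its established racemic form, obtaining the enantiomer by resolution instead of reagent control. Me2Zn and achiral PhI(OH)OTs give the phenyl(tosyloxy)iodanyl enolonium F1, which collapses to the racemic bromodienone F2. Zn/AcOH then gives the racemic vinylogous acid F3. Half an equivalent of 1-phenylethylamine in EtOAc/heptane crystallises the 1-phenylethylammonium salt of the (R)-acid F4; the amine is of the handedness that makes this salt the less soluble one. A wash with dilute HCl comes back to the route at 8.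

**Step 2.** The bromophloroglucinol may transfer or disproportionate bromine under base, or may O-alkylate.
The fallback sets out from 1 and inverts the order of events. Unblocked 1 is geranylated (K2CO3, acetone) to the known 3-geranyl-2,4,6-trihydroxyacetophenone F5, which is freed from the digeranyl by-product by chromatography. The remaining ring CH is then brominated with NBS in CH2Cl2 at −78 °C, where the ring reacts far faster than the trisubstituted alkenes. This comes back to the route at 4.

**Step 6.** The Mannich base may be reluctant to release 15, or amine-promoted methylene exchange may scramble the halves.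
The fallback sets out from 8 and exchanges the roles of the two halves. Compound 8 and Eschenmoser's salt give the ring-B Mannich base F6. On warming with 13, F6 loses dimethylamine to give the exo-methylene trione F7, a stronger acceptor than 15. The free aromatic CH of 13 adds to it, which comes back to the route at 16.

## Further compounds
F1 | step 3 | phenyl(tosyloxy)iodanyl enolonium of 4 (bound through the oxygen between C–Br and C–geranyl) | CC(=O)c1c(O)c(Br)c(OI(OS(=O)(=O)c2ccc(C)cc2)c2ccccc2)c(C/C=C(\C)CCC=C(C)C)c1O
F2 | step 3 | racemic 2-acetyl-6-bromo-4-[(2E)-3,7-dimethylocta-2,6-dien-1-yl]-3,5-dihydroxy-4-methylcyclohexa-2,5-dien-1-one | O=C1C(Br)=C(O)C(C)(C/C=C(\C)CCC=C(C)C)C(O)=C1C(C)=O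
F3 | step 3 | racemic 2-acetyl-4-[(2E)-3,7-dimethylocta-2,6-dien-1-yl]-3,5-dihydroxy-4-methylcyclohexa-2,5-dien-1-one | O=C1C=C(O)C(C)(C/C=C(\C)CCC=C(C)C)C(O)=C1C(C)=O
F4 | step 3 | 1-phenylethylammonium salt of the (4R)-acid 8 (one enantiomer of the amine, whose configuration the SMILES omits) | O=C1C=C(O)[C@@](C)(C/C=C(\C)CCC=C(C)C)C([O-])=C1C(C)=O.CC([NH3+])c1ccccc1
F5 | step 2 | 1-{3-[(2E)-3,7-dimethylocta-2,6-dien-1-yl]-2,4,6-trihydroxyphenyl}ethan-1-one | CC(=O)c1c(O)cc(O)c(C/C=C(\C)CCC=C(C)C)c1O
F6 | step 6 | (4R)-2-acetyl-6-[(dimethylamino)methyl]-4-[(2E)-3,7-dimethylocta-2,6-dien-1-yl]-3,5-dihydroxy-4-methylcyclohexa-2,5-dien-1-one | CN(C)CC1=C(O)[C@@](C)(C/C=C(\C)CCC=C(C)C)C(O)=C(C(C)=O)C1=O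
F7 | step 6 | (4S)-2-acetyl-4-[(2E)-3,7-dimethylocta-2,6-dien-1-yl]-3-hydroxy-4-methyl-6-methylidenecyclohex-2-ene-1,5-dione (same spatial arrangement as 8, descriptor changed by CIP ranking) | C=C1C(=O)[C@@](C)(C/C=C(\C)CCC=C(C)C)C(O)=C(C(C)=O)C1=O
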